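## The problem

Target 19, 2-methoxy-6-nonadecylcyclohexa-2,5-diene-1,4-dione, is a single six-membered carbocycle. C1 and C4 are the quinone carbonyl carbons, C2 carries the methoxy group, C6 carries an unbranched nineteen-carbon chain, and C3 and C5 are CH. There is no stereocentre and no double-bond geometry, so nothing can or must exert stereocontrol; the difficulty is purely regiochemical. Three oxygens have to sit in a 1,2,4-array with the chain ortho to the C1 oxygen and meta to the other two. C1, flanked by methoxy and chain, is the hardest position to reach by oxidation or metalation of a preformed arene. The chain is chemically inert but makes every intermediate waxy and poorly soluble in polar media, which matters for the ionic steps. The methoxyquinone is a vinylogous ester and a Michael acceptor that will not tolerate nucleophiles, strong base or reducing conditions, so it must be unveiled last from a hydroquinone. The enabling feature is that the segment C2(OMe)–C3–C4(O)–C5 has the oxygen pattern of a 1,1-dimethoxy-3-silyloxybutadiene, while the pair C6/C1 maps onto an alkyne that carries the chain at one end and an acetyl group, exchangeable for oxygen, at the other.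

## Retrosynthesis

**19 to 18.** No skeletal bond is cut first; only the oxidation level is lowered, from quinone 19 to 2-methoxy-6-nonadecylbenzene-1,4-diol 18. This puts the one fragile functional group into the final step. The forward reaction needs only a mild, neutral two-electron oxidant, and a para-hydroquinone has a single possible quinone.

**18 to 16.** The C1–O bond of 18 is exchanged for a C1–C(acetyl) bond, giving 1-(4-hydroxy-2-methoxy-6-nonadecylphenyl)ethan-1-one 16. The neighbouring option, oxidising a C1–H bond of a 3,5-disubstituted phenol, would place the regiochemical burden on the most hindered ring position at the end of the route. A carbon substituent at C1 is fixed by construction and is converted at the same carbon by aryl migration. 16 already has the free para-hydroxyl that a Dakin oxidation requires. The forward step must make the hindered ketone accept peroxide and the aryl group migrate in preference to methyl.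

**16 to 13 + 6.** The ring bonds C1–C2 and C5–C6 are cut, giving 1,1-dimethoxy-3-(trimethylsilyloxy)buta-1,3-diene 13 and tricos-3-yn-2-one 6. Cutting the chain–C6 bond instead would leave a tetrasubstituted arene whose substitution pattern would still have to be built. Cutting other ring-bond pairs gives three-carbon partners in which the two oxygens are no longer differentiated. This cut removes the ring altogether and leaves two acyclic pieces. One holds both oxygens already distinguished as methyl ether and silyl ether, the other holds the chain and the latent C1 oxygen. The forward reaction must show one regiochemistry and must cope with an internal, β-alkylated ynone.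

**6 to 2 + 3.** The bond between the carbonyl carbon and the alkyne of 6 is cut, giving henicos-1-yne 2 and N-methoxy-N-methylacetamide 3. Acylating a metalated alkyne is more direct than oxidising a propargylic alcohol, and the N-methoxy-N-methylamide stops cleanly at the ketone. The forward step asks only for clean lithiation of a terminal alkyne.

**2 to 1.** The C(sp)–C(sp3) bond of 2 is cut, giving 1-bromononadecane 1 and a two-carbon acetylide nucleophile. All twenty-one carbons of 2 then come from one commercial bromide and the simplest alkyne unit. The forward reaction is a substitution at a primary carbon and must avoid elimination and double alkylation.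

**13 to 12.** The O–Si bond of 13 is cut, giving 4,4-dimethoxybut-3-en-2-one 12. The methyl group is the only enolisable position of 12, so only one silyl dienol ether can form.

**12 to 10.** Both C–OMe bonds of 12 are cut, giving 4,4-dichlorobut-3-en-2-one 10. The β-carbon of this enone carries two leaving groups, so two addition–elimination events with methoxide build the ketene acetal.

**10 to 7 + 8.** The C2–C3 bond of 10 is cut, giving acetyl chloride 7 and 1,1-dichloroethene 8, both bulk chemicals. The forward reaction is an acylation of the alkene at its CH2 terminus followed by loss of hydrogen chloride.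

## Roads not taken

**Alternative 1:** The cut is at the C6–chain bond and at the C1–O bond, which first appears as a C1–B bond; the ring is bought as 1-iodo-2,4-dimethoxybenzene A1.

- **Forward key step.** A1, bromide 1 and bis(pinacolato)diboron A2 would be joined in a Catellani reaction. Palladium, relayed by a strained bicyclic olefin, alkylates the free ortho position and ends with ipso-borylation, giving 2-(2,4-dimethoxy-6-nonadecylphenyl)-4,4,5,5-tetramethyl-1,3,2-dioxaborolane A3. Oxidation of the C–B bond would give 2,4-dimethoxy-6-nonadecylphenol A4, and oxidative demethylation would give 19.
- **Merits.** Three steps from purchased materials, full convergence, and no ring construction.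
- **Weak points.** Three components must react in the right order. Direct borylation of A1 by A2 competes before the relay starts. An unactivated primary alkyl bromide adds slowly to the divalent palladacycle on the way to tetravalent palladium. Methoxy is a small ortho blocking group for the olefin-extrusion step. A3 is a di-ortho-substituted, electron-rich arylboronate prone to protodeboronation. The last oxidation of A4 must choose loss of the para methoxy group over the ortho one.
- **Comparison.** This road is clearly shorter. The chosen plan offers instead steps that are all two-component reactions of established types, regiochemistry set by the polarity of the partners and not by catalyst tuning, and a final oxidation of 18 with only one outcome.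

**Alternative 2:** The cut runs through two bonds of a saturated ring. Dimethyl malonate A5 supplies one ring carbon and one carbonyl, and (E)-tricos-3-en-2-one A6 supplies the other four ring carbons.

- **Forward key step.** Conjugate addition of A5 to A6 under alkoxide base, intramolecular Claisen closure of the methyl ketone enolate onto an ester, then saponification and decarboxylation, give 5-nonadecylcyclohexane-1,3-dione A7. The mono-methyl enol ether 3-methoxy-5-nonadecylcyclohex-2-en-1-one A8 would be dehydrogenated to 3-methoxy-5-nonadecylphenol A9, and a Teuber oxidation would give 19.
- **Merits.** Cheap reagents, robust enolate chemistry, no moisture-sensitive diene, and a symmetrical dione that raises no regiochemical question in the ring-forming step.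
- **Weak points.** A6 needs its own short preparation. The ring arrives at the wrong oxidation level and must be dehydrogenated. The third oxygen is introduced by radical oxidation of the arene C–H between methoxy and chain, the most hindered position, where para-quinone formation competes with ortho-quinone formation.
- **Comparison.** Step count is similar to the chosen plan and the reagents are easier to handle. The chosen plan offers instead a ring that is born aromatic with its two oxygens differentiated, and a C1 oxygen whose position is fixed by the carbon skeleton.

**Alternative 3:** The cut separates a four-carbon and a two-carbon unit of the arene: 3-nonadecylcyclobut-2-en-1-one A10 and methoxyacetylene A11.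

- **Forward key step.** Heating A10 with A11 starts a Danheiser benzannulation: electrocyclic opening to a vinylketene, [2+2] addition of the ynol ether, a second four-electron opening, six-electron closure and tautomerisation, giving A9. A Teuber oxidation would then give 19. A10 would come from alkyne 2 by a ketene [2+2] cycloaddition and dehalogenation.
- **Merits.** Regiospecific and convergent; it reaches the methoxyphenol directly in about five steps, fewer than the chosen plan.
- **Weak points.** A11 is a volatile, labile ynol ether that must be prepared and used fresh. The long-chain cyclobutenone needs a halogenated ketene and a reductive step. The route ends with the same para-selective C–H oxidation at the hindered position as alternative 2.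
- **Comparison.** This road is shorter and just as regiospecific in its ring-forming step. The chosen plan offers instead stable, inexpensive building blocks and the Dakin exchange, which places the third oxygen without any regiochemical question.

Key step: step 6

Remark on the chemistry: 19 has no stereocentre. The transient species 5 (racemic) and 11 (mixture of double-bond isomers) lose their stereochemical features in the same flask.

## Route

Step 1
Reactants: 1 1-bromononadecane
Product: 2 henicos-1-yne
Conditions: LiC≡CH·H2NCH2CH2NH2 (excess), DMSO/THF, 10 °C to rt
Reagents that add atoms: lithium acetylide–ethylenediamine complex, [Li+].[C-]#C.NCCN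
Why: SN2 alkylation of an acetylide by a primary bromide; DMSO leaves the anion poorly solvated and reactive, THF keeps the waxy bromide in solution, and the excess of reagent suppresses a second alkylation.

Step 2
Reactants: 2 henicos-1-yne; 3 N-methoxy-N-methylacetamide
Product: 6 tricos-3-yn-2-one, via henicos-1-yn-1-yllithium 4 (not isolated), via lithium 2-[methoxy(methyl)amino]tricos-3-yn-2-olate 5 (not isolated)
Conditions: n-BuLi, THF, −40 to 0 °C; then 3, −40 °C to rt; 1 M HCl, 0 °C
Reagents that add atoms: none
Why: Weinreb ketone synthesis: the terminal alkyne is deprotonated to 4, which adds once to the amide; the chelated adduct 5 survives until the acidic quench, so no tertiary alcohol forms.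

Step 3
Reactants: 7 acetyl chloride; 8 1,1-dichloroethene
Product: 10 4,4-dichlorobut-3-en-2-one, via 4,4,4-trichlorobutan-2-one 9 (not isolated)
Conditions: AlCl3, CH2Cl2, 0 °C to rt; ice/aq HCl; distillation under reduced pressure (−HCl)
Reagents that add atoms: none
Why: Friedel–Crafts-type acylation of an alkene: the acylium ion attacks the CH2 terminus to give a chlorine-stabilised cation that is trapped by chloride as 9; loss of HCl on distillation gives the conjugated enone.

Step 4
Reactants: 10 4,4-dichlorobut-3-en-2-one
Product: 12 4,4-dimethoxybut-3-en-2-one, via 4-chloro-4-methoxybut-3-en-2-one 11 (not isolated)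
Conditions: NaOMe (2.2 equiv), MeOH, 0 °C to rt
Reagents that add atoms: sodium methoxide, [Na+].[O-]C
Why: Twofold nucleophilic vinylic substitution by addition–elimination at the β-carbon of the enone; each chloride leaves in turn from the stabilised enolate.

Step 5
Reactants: 12 4,4-dimethoxybut-3-en-2-one
Product: 13 1,1-dimethoxy-3-(trimethylsilyloxy)buta-1,3-diene
Conditions: Me3SiCl, Et3N, ZnCl2 (cat.), toluene, rt to 40 °C; filtration under N2, distillation
Reagents that add atoms: chlorotrimethylsilane, C[Si](C)(C)Cl
Why: Silyl enol ether formation by ZnCl2-assisted soft enolisation; the methyl group is the only enolisable position of 12, so only the cross-conjugated 2-silyloxydiene can form.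

Step 6
Reactants: 13 1,1-dimethoxy-3-(trimethylsilyloxy)buta-1,3-diene; 6 tricos-3-yn-2-one
Product: 16 1-(4-hydroxy-2-methoxy-6-nonadecylphenyl)ethan-1-one, via cyclohexadiene cycloadduct 14 (not isolated), via aryl trimethylsilyl ether 15 (not isolated)
Conditions: 13 (2–3 equiv), toluene, 110 °C, sealed vessel, Ar; then 1 M HCl, THF, rt
Reagents that add atoms: none
Why: Normal-electron-demand Diels–Alder reaction followed by aromatisation, the known route from 1,1-dialkoxy-3-silyloxybutadienes and acetylenic carbonyl compounds to resorcinol monoethers. The CH2 terminus of 13 has the largest HOMO coefficient because the silyloxy group and, through the diene, the ketene acetal both push electron density onto it; it bonds to the chain-bearing β-carbon of 6 (future C5–C6), while the ketene acetal carbon bonds to the acetyl-bearing α-carbon (future C1–C2), in one asynchronous step. The ring closes by this intermolecular [4+2] mode, four ring atoms from the diene and two from the alkyne, to give cyclohexa-1,4-diene 14. 14 loses methanol by 1,4-elimination between the ketal carbon and the ring CH2, driven by aromatisation, to give 15, and dilute acid cleaves the O–Si bond to 16. No stereocentre is created, since the ketal carbon of 14 bears two identical methoxy groups and becomes planar on aromatisation. The selectivity required is regiochemical and is secured by the matched polarisation of the partners, which places the chain meta to both oxygens and the acetyl group between methoxy and chain. Thermal conditions without Lewis acid keep the ketone carbonyl from acting as a heterodienophile, and excess diene at high concentration compensates for the lower reactivity of an internal alkyne.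

Step 7
Reactants: 16 1-(4-hydroxy-2-methoxy-6-nonadecylphenyl)ethan-1-one
Product: 18 2-methoxy-6-nonadecylbenzene-1,4-diol, via 4-hydroxy-2-methoxy-6-nonadecylphenyl acetate 17 (not isolated)
Conditions: 30% aq H2O2, NaOH, THF/MeOH/H2O (degassed), 0 °C to rt, N2; then aq HCl
Reagents that add atoms: hydrogen peroxide, OO
Why: Dakin oxidation: hydroperoxide adds to the ketone, which is twisted out of conjugation by its two ortho substituents and therefore not deactivated by the para-phenoxide; the electron-rich aryl group migrates to oxygen to give acetate 17, which is saponified in the same flask.

Step 8
Reactants: 18 2-methoxy-6-nonadecylbenzene-1,4-diol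
Product: 19 2-methoxy-6-nonadecylcyclohexa-2,5-diene-1,4-dione
Conditions: Ag2O, Et2O, rt, dark
Reagents that add atoms: none
Why: Two-electron oxidation of a para-hydroquinone to the quinone by Ag2O under neutral, non-nucleophilic conditions that leave the methoxyquinone untouched; only one quinone can form.

## Compound list

1 | 1-bromononadecane | CCCCCCCCCCCCCCCCCCCBr | starting material
2 | henicos-1-yne | CCCCCCCCCCCCCCCCCCCC#C | intermediate
3 | N-methoxy-N-methylacetamide | CON(C)C(C)=O | starting material
4 | henicos-1-yn-1-yllithium | CCCCCCCCCCCCCCCCCCCC#C[Li] | intermediate
5 | lithium 2-[methoxy(methyl)amino]tricos-3-yn-2-olate (racemic) | CCCCCCCCCCCCCCCCCCCC#CC(C)(O[Li])N(C)OC | intermediate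
6 | tricos-3-yn-2-one | CCCCCCCCCCCCCCCCCCCC#CC(C)=O | intermediate
7 | acetyl chloride | CC(=O)Cl | starting material
8 | 1,1-dichloroethene | ClC(Cl)=C | starting material
9 | 4,4,4-trichlorobutan-2-one | CC(=O)CC(Cl)(Cl)Cl | intermediate
10 | 4,4-dichlorobut-3-en-2-one | CC(=O)C=C(Cl)Cl | intermediate
11 | 4-chloro-4-methoxybut-3-en-2-one (mixture of double-bond isomers) | CC(=O)C=C(Cl)OC | intermediate
12 | 4,4-dimethoxybut-3-en-2-one | CC(=O)C=C(OC)OC | intermediate
13 | 1,1-dimethoxy-3-(trimethylsilyloxy)buta-1,3-diene | COC(OC)=CC(=C)O[Si](C)(C)C | intermediate
14 | 1-[6,6-dimethoxy-2-nonadecyl-4-(trimethylsilyloxy)cyclohexa-1,4-dien-1-yl]ethan-1-one | CCCCCCCCCCCCCCCCCCCC1=C(C(C)=O)C(OC)(OC)C=C(O[Si](C)(C)C)C1 | intermediate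
15 | 1-[2-methoxy-6-nonadecyl-4-(trimethylsilyloxy)phenyl]ethan-1-one | CCCCCCCCCCCCCCCCCCCc1cc(O[Si](C)(C)C)cc(OC)c1C(C)=O | intermediate
16 | 1-(4-hydroxy-2-methoxy-6-nonadecylphenyl)ethan-1-one | CCCCCCCCCCCCCCCCCCCc1cc(O)cc(OC)c1C(C)=O | intermediate
17 | 4-hydroxy-2-methoxy-6-nonadecylphenyl acetate | CCCCCCCCCCCCCCCCCCCc1cc(O)cc(OC)c1OC(C)=O | intermediate
18 | 2-methoxy-6-nonadecylbenzene-1,4-diol | CCCCCCCCCCCCCCCCCCCc1cc(O)cc(OC)c1O | intermediate
19 | 2-methoxy-6-nonadecylcyclohexa-2,5-diene-1,4-dione | CCCCCCCCCCCCCCCCCCCC1=CC(=O)C=C(OC)C1=O | target

## Step count and least certain steps

Total step count: 8. Longest linear sequence: 6 (steps 3, 4, 5, 6, 7, 8); steps 1 and 2 form the two-step ynone branch that joins at step 6.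

**Step 6 (key step).** The most likely failure is a cycloaddition too slow to compete with thermal and hydrolytic degradation of the diene, because the β-alkyl group makes the ynone both less electrophilic and more hindered. Conjugate addition without ring closure is the second risk.
- Fallback: it sets out from alkyne 2. Lithiation to 4 and formylation with DMF would give docos-2-ynal F1, a smaller and more strongly activated dienophile. Heating F1 with 13 without Lewis acid, then loss of methanol and acidic desilylation, should give 4-hydroxy-2-methoxy-6-nonadecylbenzaldehyde F2. Dakin oxidation of F2 with alkaline H2O2, the classical aldehyde case, returns to the route at 18.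

**Step 7.** The most likely failures are incomplete addition of hydroperoxide to the doubly ortho-substituted ketone, and over-oxidation of the electron-rich hydroquinone once it is set free in alkaline peroxide.
- Fallback: it sets out from 16 and keeps the ring oxygens acylated during the oxidation. Acetylation (Ac2O, pyridine) would give 4-acetyl-3-methoxy-5-nonadecylphenyl acetate F3. Baeyer–Villiger oxidation with 3-chloroperbenzoic acid in CH2Cl2 would give 2-methoxy-6-nonadecyl-1,4-phenylene diacetate F4. Methanolysis (K2CO3, MeOH, N2) returns to the route at 18.

**Step 5.** The most likely failure is hydrolytic reversion of the silyl dienol ether during filtration and distillation, caused by moisture or traces of ammonium salt, which would leave too little intact diene for step 6.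
- Fallback: it sets out from 12 and uses a sturdier silyl group. Soft enolisation with tert-butyldimethylsilyl triflate and Et3N would give tert-butyl[(4,4-dimethoxybuta-1,3-dien-2-yl)oxy]dimethylsilane F5. Cycloaddition of F5 with 6 and loss of methanol would give 1-[4-(tert-butyldimethylsilyloxy)-2-methoxy-6-nonadecylphenyl]ethan-1-one F6, which can be chromatographed. Cleavage with Bu4NF returns to the route at 16.

**Step 1.** The most likely failure is sluggish substitution, because the long-chain bromide dissolves poorly in DMSO; on warming, dehydrobromination and base-induced migration of the triple bond would take over.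
- Fallback: it sets out from 1 and avoids acetylide substitution. Magnesium insertion would give nonadecylmagnesium bromide F7. Formylation with DMF and acidic work-up would give icosanal F8. Ohira–Bestmann homologation (dimethyl (1-diazo-2-oxopropyl)phosphonate, K2CO3, MeOH) returns to the route at 2.

## Further compounds

F1 | step 6 | docos-2-ynal | CCCCCCCCCCCCCCCCCCCC#CC=O
F2 | step 6 | 4-hydroxy-2-methoxy-6-nonadecylbenzaldehyde | CCCCCCCCCCCCCCCCCCCc1cc(O)cc(OC)c1C=O
F3 | step 7 | 4-acetyl-3-methoxy-5-nonadecylphenyl acetate | CCCCCCCCCCCCCCCCCCCc1cc(OC(C)=O)cc(OC)c1C(C)=O
F4 | step 7 | 2-methoxy-6-nonadecyl-1,4-phenylene diacetate | CCCCCCCCCCCCCCCCCCCc1cc(OC(C)=O)cc(OC)c1OC(C)=O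
F5 | step 5 | tert-butyl[(4,4-dimethoxybuta-1,3-dien-2-yl)oxy]dimethylsilane | COC(OC)=CC(=C)O[Si](C)(C)C(C)(C)C
F6 | step 5 | 1-[4-(tert-butyldimethylsilyloxy)-2-methoxy-6-nonadecylphenyl]ethan-1-one | CCCCCCCCCCCCCCCCCCCc1cc(O[Si](C)(C)C(C)(C)C)cc(OC)c1C(C)=O
F7 | step 1 | nonadecylmagnesium bromide | CCCCCCCCCCCCCCCCCCC[Mg]Br
F8 | step 1 | icosanal | CCCCCCCCCCCCCCCCCCCC=O
A1 | alternative 1 | 1-iodo-2,4-dimethoxybenzene | COc1ccc(I)c(OC)c1
A2 | alternative 1 | bis(pinacolato)diboron | CC1(C)OB(OC1(C)C)B1OC(C)(C)C(C)(C)O1
A3 | alternative 1 | 2-(2,4-dimethoxy-6-nonadecylphenyl)-4,4,5,5-tetramethyl-1,3,2-dioxaborolane | CCCCCCCCCCCCCCCCCCCc1cc(OC)cc(OC)c1B1OC(C)(C)C(C)(C)O1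
A4 | alternative 1 | 2,4-dimethoxy-6-nonadecylphenol | CCCCCCCCCCCCCCCCCCCc1cc(OC)cc(OC)c1O
A5 | alternative 2 | dimethyl malonate | COC(=O)CC(=O)OC
A6 | alternative 2 | (E)-tricos-3-en-2-one | CCCCCCCCCCCCCCCCCCC/C=C/C(C)=O
A7 | alternative 2 | 5-nonadecylcyclohexane-1,3-dione | CCCCCCCCCCCCCCCCCCCC1CC(=O)CC(=O)C1
A8 | alternative 2 | 3-methoxy-5-nonadecylcyclohex-2-en-1-one (racemic) | CCCCCCCCCCCCCCCCCCCC1CC(=O)C=C(OC)C1
A9 | alternative 2 | 3-methoxy-5-nonadecylphenol | CCCCCCCCCCCCCCCCCCCc1cc(O)cc(OC)c1
A10 | alternative 3 | 3-nonadecylcyclobut-2-en-1-one | CCCCCCCCCCCCCCCCCCCC1=CC(=O)C1
A11 | alternative 3 | methoxyacetylene | COC#C
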